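**Plan**
- Retrosynthetic cuts, in order: the four O–Si bonds; O1–C2 of ring C (hemiketal dehydration); C2–C3; the aryl ester C–O bond.
- Enabling feature: C2 carries ring B and is at the acyl oxidation level, C3 is the oxygenated α-carbon of the ring A aryl ketone (C4), and O1 is the ring A phenol oxygen ortho to that ketone. The ring B acid can therefore sit on O1 as an aryl ester and be handed to C3 within one molecule.
- Forward: ring A ketone 6 (three steps from 2',4',5'-trihydroxyacetophenone) and ring B acid 11 (three steps from 3,4-dihydroxybenzaldehyde, prenyl ether installed first) are joined as ester 12. The acyl shift then makes C2–C3 (diketone 13), ring C, the only ring built, closes by cyclodehydration, and fluoride frees the four hydroxyls.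
- Stereochemistry: the target has no stereocentre and the prenyl double bond has no geometry; C2 of diketone 13 forms racemic and becomes sp2 in ring C.

Key step: step 8

Remark: an aryl prenyl ether is assumed to ionise under mineral or sulfonic acid, so all hydroxyls are masked as silyl ethers (removed by fluoride) and ring C is closed with a pyridinium acid.
Abbreviations: TBS = tert-butyldimethylsilyl, TBSO = tert-butyldimethylsilyloxy, TMS = trimethylsilyl.

**Route**

Step 1
Reactants: 1 2',4',5'-trihydroxyacetophenone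
Product: 2 1-[4,5-bis(TBSO)-2-hydroxyphenyl]ethanone
Conditions: TBSCl (2.2 equiv), imidazole, DMF, 0 °C to 20 °C, argon
Reagents that add atoms: tert-butyldimethylsilyl chloride (TBSCl), CC(C)(C)[Si](C)(C)Cl
Why: Phenol silylation should take the free hydroxyls at C4 and C5, while the C2 hydroxyl, hydrogen-bonded to the acetyl carbonyl, is much less nucleophilic and stays free.

Step 2
Reactants: 2 1-[4,5-bis(TBSO)-2-hydroxyphenyl]ethanone
Product: 5 1-[4,5-bis(TBSO)-2-hydroxyphenyl]-2-hydroxyethanone, via bis(trimethylsilyl) enol ether 3 (not isolated), via 2-trimethylsilyloxy ketone 4 (not isolated)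
Conditions: TMSOTf (2.4 equiv), Et3N, CH2Cl2, 0 °C; crude after NaHCO3 wash, mCPBA (1.1 equiv), NaHCO3, CH2Cl2, −10 °C; aq. citric acid, THF, 20 °C
Reagents that add atoms: 3-chloroperoxybenzoic acid (mCPBA), O=C(OO)c1cccc(Cl)c1; trimethylsilyl trifluoromethanesulfonate (TMSOTf), C[Si](C)(C)OS(=O)(=O)C(F)(F)F (its silyl groups stay only in intermediates 3 and 4)
Why: Rubottom oxidation, in which soft enolisation silylates the phenol and the methyl ketone, the peracid epoxidises the electron-rich enol ether, a 1,4 silyl shift gives the α-silyloxy ketone, and mild aqueous acid removes both TMS groups while the aryl TBS ethers persist.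

Step 3
Reactants: 5 1-[4,5-bis(TBSO)-2-hydroxyphenyl]-2-hydroxyethanone
Product: 6 1-[4,5-bis(TBSO)-2-hydroxyphenyl]-2-(TBSO)ethanone
Conditions: TBSCl (1.05 equiv), imidazole, CH2Cl2, 0 °C
Reagents that add atoms: tert-butyldimethylsilyl chloride (TBSCl), CC(C)(C)[Si](C)(C)Cl
Why: Chemoselective silylation, since the primary alcohol reacts at 0 °C much faster than the chelated C2 phenol, which must remain free for the esterification.

Step 4
Reactants: 7 3,4-dihydroxybenzaldehyde; 8 1-bromo-3-methylbut-2-ene (prenyl bromide)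
Product: 9 4-hydroxy-3-(3-methylbut-2-enyloxy)benzaldehyde
Conditions: NaH (2.1 equiv), DMSO, 20 °C; 8 (1.0 equiv), 20 °C; then 1 M HCl to pH 5, 0 °C
Reagents that add atoms: none
Why: Regioselective Williamson etherification of a catechol dianion, in which the 4-oxide is delocalised into the para formyl group, so the 3-oxide is the stronger nucleophile and takes the single equivalent of allylic bromide at oxygen.

Step 5
Reactants: 9 4-hydroxy-3-(3-methylbut-2-enyloxy)benzaldehyde
Product: 10 4-(TBSO)-3-(3-methylbut-2-enyloxy)benzaldehyde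
Conditions: TBSCl (1.2 equiv), imidazole, CH2Cl2, 0 °C to 20 °C
Reagents that add atoms: tert-butyldimethylsilyl chloride (TBSCl), CC(C)(C)[Si](C)(C)Cl
Why: Standard silylation of the one remaining phenol.

Step 6
Reactants: 10 4-(TBSO)-3-(3-methylbut-2-enyloxy)benzaldehyde
Product: 11 4-(TBSO)-3-(3-methylbut-2-enyloxy)benzoic acid
Conditions: NaClO2, NaH2PO4, 2-methyl-2-butene (large excess), t-BuOH/H2O, 0 °C to 20 °C
Reagents that add atoms: sodium chlorite (NaClO2), [Na+].[O-]Cl=O
Why: Pinnick oxidation of the aryl aldehyde at buffered pH, where the excess 2-methyl-2-butene should intercept hypochlorous acid before it adds to the prenyl double bond and the aryl silyl ether tolerates the weakly acidic medium.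

Step 7
Reactants: 6 1-[4,5-bis(TBSO)-2-hydroxyphenyl]-2-(TBSO)ethanone; 11 4-(TBSO)-3-(3-methylbut-2-enyloxy)benzoic acid
Product: 12 4,5-bis(TBSO)-2-[2-(TBSO)acetyl]phenyl 4-(TBSO)-3-(3-methylbut-2-enyloxy)benzoate
Conditions: N,N'-dicyclohexylcarbodiimide (1.2 equiv), DMAP (0.2 equiv), CH2Cl2, 20 °C
Reagents that add atoms: none
Why: Steglich esterification, in which DMAP relays the O-acylisourea as an acylpyridinium that acylates even the hydrogen-bonded C2 phenol under neutral conditions that leave the silyl ethers and the prenyl ether untouched.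

Step 8
Reactants: 12 4,5-bis(TBSO)-2-[2-(TBSO)acetyl]phenyl 4-(TBSO)-3-(3-methylbut-2-enyloxy)benzoate
Product: 13 1-[4,5-bis(TBSO)-2-hydroxyphenyl]-2-(TBSO)-3-[4-(TBSO)-3-(3-methylbut-2-enyloxy)phenyl]propane-1,3-dione (racemic at C2)
Conditions: LiN(SiMe3)2 (3.0 equiv), THF, −78 °C to −20 °C; AcOH quench at −78 °C
Reagents that add atoms: none
Why: LiN(SiMe3)2 deprotonates the only enolisable carbon, the CH2 between the ketone and the silyloxy group, and the enolate carbon adds to the ortho ester carbonyl through a six-membered cyclic transition state; the tetrahedral lithium alkoxide then expels the ring A phenoxide, a 1,5 oxygen-to-carbon aroyl shift that forms C2–C3. The closest known reaction type is the Baker–Venkataraman rearrangement of 2-aroyloxy-ω-alkoxyacetophenones under lithium amide bases. No ring persists in the product, since the cyclic alkoxide formed by 6-exo-trig attack is transient and ring C is closed only in step 9. The new stereocentre at C2 forms without control as a racemate, is acidic, and becomes sp2 C3 in the next step, so none is needed. The step needs C-acylation at that one carbon by the ring B acyl group only, which the single enolisable site and the ester tether secure. Excess base converts the product into its phenoxide and diketonate, which pulls the equilibrium, and the low temperature should keep silyl migration in the α-silyloxy enolate and amide attack on the ester from competing.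

Step 9
Reactants: 13 1-[4,5-bis(TBSO)-2-hydroxyphenyl]-2-(TBSO)-3-[4-(TBSO)-3-(3-methylbut-2-enyloxy)phenyl]propane-1,3-dione
Product: 15 3,6,7-tris(TBSO)-2-[4-(TBSO)-3-(3-methylbut-2-enyloxy)phenyl]chromen-4-one, via hemiketal 14 (not isolated)
Conditions: pyridinium p-toluenesulfonate (0.3 equiv), toluene, 4 Å molecular sieves, 80 °C
Reagents that add atoms: none
Why: Acid-catalysed cyclodehydration of an o-hydroxyaryl 1,3-diketone, the closing stage of the Baker–Venkataraman flavone synthesis, in which the phenol adds 6-exo-trig to the ring B ketone and the hemiketal loses water toward the acidic C3–H; the weak pyridinium acid is chosen because it should not ionise the prenyl ether or the aryl silyl ethers.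

Step 10
Reactants: 15 3,6,7-tris(TBSO)-2-[4-(TBSO)-3-(3-methylbut-2-enyloxy)phenyl]chromen-4-one
Product: 16 3,6,7-trihydroxy-2-[4-hydroxy-3-(3-methylbut-2-enyloxy)phenyl]chromen-4-one (CNP0086069.0)
Conditions: Bu4NF (4.4 equiv), AcOH (4.4 equiv), THF, 0 °C, argon; dilute citric acid work-up
Reagents that add atoms: none
Why: Fluoride cleaves the three aryl silyl ethers and the C3 enol silyl ether through pentacoordinate silicon, the acetic acid protonates the released phenoxides so that the catechol and flavonol are not exposed to base and air, and the prenyl ether is inert to fluoride.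

**Compound list**
1 | 2',4',5'-trihydroxyacetophenone | CC(=O)c1cc(O)c(O)cc1O | starting material
2 | 1-[4,5-bis(TBSO)-2-hydroxyphenyl]ethanone | CC(=O)c1cc(O[Si](C)(C)C(C)(C)C)c(O[Si](C)(C)C(C)(C)C)cc1O | intermediate
3 | [1-[4,5-bis(TBSO)-2-(trimethylsilyloxy)phenyl]ethenyloxy]trimethylsilane | C=C(O[Si](C)(C)C)c1cc(O[Si](C)(C)C(C)(C)C)c(O[Si](C)(C)C(C)(C)C)cc1O[Si](C)(C)C | intermediate
4 | 1-[4,5-bis(TBSO)-2-(trimethylsilyloxy)phenyl]-2-(trimethylsilyloxy)ethanone | C[Si](C)(C)OCC(=O)c1cc(O[Si](C)(C)C(C)(C)C)c(O[Si](C)(C)C(C)(C)C)cc1O[Si](C)(C)C | intermediate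
5 | 1-[4,5-bis(TBSO)-2-hydroxyphenyl]-2-hydroxyethanone | OCC(=O)c1cc(O[Si](C)(C)C(C)(C)C)c(O[Si](C)(C)C(C)(C)C)cc1O | intermediate
6 | 1-[4,5-bis(TBSO)-2-hydroxyphenyl]-2-(TBSO)ethanone | CC(C)(C)[Si](C)(C)OCC(=O)c1cc(O[Si](C)(C)C(C)(C)C)c(O[Si](C)(C)C(C)(C)C)cc1O | intermediate
7 | 3,4-dihydroxybenzaldehyde | O=Cc1ccc(O)c(O)c1 | starting material
8 | 1-bromo-3-methylbut-2-ene (prenyl bromide) | CC(C)=CCBr | starting material
9 | 4-hydroxy-3-(3-methylbut-2-enyloxy)benzaldehyde | CC(C)=CCOc1cc(C=O)ccc1O | intermediate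
10 | 4-(TBSO)-3-(3-methylbut-2-enyloxy)benzaldehyde | CC(C)=CCOc1cc(C=O)ccc1O[Si](C)(C)C(C)(C)C | intermediate
11 | 4-(TBSO)-3-(3-methylbut-2-enyloxy)benzoic acid | CC(C)=CCOc1cc(C(=O)O)ccc1O[Si](C)(C)C(C)(C)C | intermediate
12 | 4,5-bis(TBSO)-2-[2-(TBSO)acetyl]phenyl 4-(TBSO)-3-(3-methylbut-2-enyloxy)benzoate | CC(C)=CCOc1cc(C(=O)Oc2cc(O[Si](C)(C)C(C)(C)C)c(O[Si](C)(C)C(C)(C)C)cc2C(=O)CO[Si](C)(C)C(C)(C)C)ccc1O[Si](C)(C)C(C)(C)C | intermediate
13 | 1-[4,5-bis(TBSO)-2-hydroxyphenyl]-2-(TBSO)-3-[4-(TBSO)-3-(3-methylbut-2-enyloxy)phenyl]propane-1,3-dione, racemic | CC(C)=CCOc1cc(C(=O)C(O[Si](C)(C)C(C)(C)C)C(=O)c2cc(O[Si](C)(C)C(C)(C)C)c(O[Si](C)(C)C(C)(C)C)cc2O)ccc1O[Si](C)(C)C(C)(C)C | intermediate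
14 | 2-hydroxy-3,6,7-tris(TBSO)-2-[4-(TBSO)-3-(3-methylbut-2-enyloxy)phenyl]chroman-4-one, diastereomer mixture | CC(C)=CCOc1cc(C2(O)Oc3cc(O[Si](C)(C)C(C)(C)C)c(O[Si](C)(C)C(C)(C)C)cc3C(=O)C2O[Si](C)(C)C(C)(C)C)ccc1O[Si](C)(C)C(C)(C)C | intermediate
15 | 3,6,7-tris(TBSO)-2-[4-(TBSO)-3-(3-methylbut-2-enyloxy)phenyl]chromen-4-one | CC(C)=CCOc1cc(-c2oc3cc(O[Si](C)(C)C(C)(C)C)c(O[Si](C)(C)C(C)(C)C)cc3c(=O)c2O[Si](C)(C)C(C)(C)C)ccc1O[Si](C)(C)C(C)(C)C | intermediate
16 | 3,6,7-trihydroxy-2-[4-hydroxy-3-(3-methylbut-2-enyloxy)phenyl]chromen-4-one (CNP0086069.0) | CC(C)=CCOc1cc(-c2oc3cc(O)c(O)cc3c(=O)c2O)ccc1O | target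

**Step count**
Total: 10 steps. Longest linear sequence: 7 steps (steps 1, 2, 3, 7, 8, 9, 10; the ring B branch through steps 4, 5, 6 is equally long).

**Steps most likely to fail**

Step 9. The dehydration of hemiketal 14 may stall under the weak pyridinium acid, and forcing it with a stronger acid would ionise the allylic carbon–oxygen bond of the prenyl ether. The fallback sets out from 7 and returns at 15. It carries an allyl ether, inert to sulfonic acid, through the ring closure and builds the prenyl group afterwards by olefin cross-metathesis. Dianion alkylation of 7 with allyl bromide (NaH, DMSO) should give 3-(allyloxy)-4-hydroxybenzaldehyde F1. Silylation (TBSCl, imidazole) would give 3-(allyloxy)-4-(TBSO)benzaldehyde F2, and Pinnick oxidation 3-(allyloxy)-4-(TBSO)benzoic acid F3. Steglich esterification of F3 with 6 would give 4,5-bis(TBSO)-2-[2-(TBSO)acetyl]phenyl 3-(allyloxy)-4-(TBSO)benzoate F4. LiN(SiMe3)2 would rearrange it to 1-[4,5-bis(TBSO)-2-hydroxyphenyl]-2-(TBSO)-3-[3-(allyloxy)-4-(TBSO)phenyl]propane-1,3-dione F5. Catalytic p-toluenesulfonic acid in toluene at 80 °C would then close ring C to 2-[3-(allyloxy)-4-(TBSO)phenyl]-3,6,7-tris(TBSO)chromen-4-one F6. Cross-metathesis of F6 with excess 2-methyl-2-butene under the second-generation Grubbs catalyst (CH2Cl2, 40 °C) should exchange the terminal methylene for an isopropylidene unit and deliver 15.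

Step 8. The acyl transfer needs warming, and in that time the α-silyloxy enolate may undergo a 1,4 oxygen-to-oxygen silyl shift, or the amide base may cleave the hindered aryl ester. The fallback sets out from 6 and 11 and returns at 13, replacing the tethered transfer by direct C-acylation with a faster acyl donor. Acid 11 would be converted under neutral conditions with 1-chloro-N,N,2-trimethylprop-1-en-1-amine (CH2Cl2, 0 °C) into 4-(TBSO)-3-(3-methylbut-2-enyloxy)benzoyl chloride F7. The dilithium phenoxide-enolate of 6 (LiN(SiMe3)2, 3.2 equiv, THF, −78 °C) would then be acylated at carbon by F7 at −78 °C, cold enough that silyl migration should not compete, and an AcOH quench should give 13.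

Step 4. The dianion alkylation may discriminate poorly between the two oxygens, or run on to the bis-ether or to C-prenylation. The fallback sets out from 7 and returns at 9, blocking the more acidic oxygen first. Weak-base alkylation (allyl bromide, NaHCO3, NaI, DMF, 40 °C) should take only the para hydroxyl and give 4-(allyloxy)-3-hydroxybenzaldehyde F8. Williamson etherification with 8 (K2CO3, DMF) would give 4-(allyloxy)-3-(3-methylbut-2-enyloxy)benzaldehyde F9. Pd(PPh3)4 (zerovalent palladium, catalytic) with morpholine in THF at 20 °C should then remove the allyl group, which ionises to the π-allyl complex much faster than the trisubstituted prenyl ether, and give 9.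

**Further compounds**
F1 | step 9 | 3-(allyloxy)-4-hydroxybenzaldehyde | C=CCOc1cc(C=O)ccc1O
F2 | step 9 | 3-(allyloxy)-4-(TBSO)benzaldehyde | C=CCOc1cc(C=O)ccc1O[Si](C)(C)C(C)(C)C
F3 | step 9 | 3-(allyloxy)-4-(TBSO)benzoic acid | C=CCOc1cc(C(=O)O)ccc1O[Si](C)(C)C(C)(C)C
F4 | step 9 | 4,5-bis(TBSO)-2-[2-(TBSO)acetyl]phenyl 3-(allyloxy)-4-(TBSO)benzoate | C=CCOc1cc(C(=O)Oc2cc(O[Si](C)(C)C(C)(C)C)c(O[Si](C)(C)C(C)(C)C)cc2C(=O)CO[Si](C)(C)C(C)(C)C)ccc1O[Si](C)(C)C(C)(C)C
F5 | step 9 | 1-[4,5-bis(TBSO)-2-hydroxyphenyl]-2-(TBSO)-3-[3-(allyloxy)-4-(TBSO)phenyl]propane-1,3-dione | C=CCOc1cc(C(=O)C(O[Si](C)(C)C(C)(C)C)C(=O)c2cc(O[Si](C)(C)C(C)(C)C)c(O[Si](C)(C)C(C)(C)C)cc2O)ccc1O[Si](C)(C)C(C)(C)C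
F6 | step 9 | 2-[3-(allyloxy)-4-(TBSO)phenyl]-3,6,7-tris(TBSO)chromen-4-one | C=CCOc1cc(-c2oc3cc(O[Si](C)(C)C(C)(C)C)c(O[Si](C)(C)C(C)(C)C)cc3c(=O)c2O[Si](C)(C)C(C)(C)C)ccc1O[Si](C)(C)C(C)(C)C
F7 | step 8 | 4-(TBSO)-3-(3-methylbut-2-enyloxy)benzoyl chloride | CC(C)=CCOc1cc(C(=O)Cl)ccc1O[Si](C)(C)C(C)(C)C
F8 | step 4 | 4-(allyloxy)-3-hydroxybenzaldehyde | O=Cc1ccc(OCC=C)c(O)c1
F9 | step 4 | 4-(allyloxy)-3-(3-methylbut-2-enyloxy)benzaldehyde | O=Cc1ccc(OCC=C)c(OCC=C(C)C)c1
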